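A direct plan would make ring A first. 2,4-Dimethoxybenzene-1,3,5-triol A1 would be C-acylated with methoxyacetonitrile (Hoesch) to the ω-methoxyacetophenone A2. An Allan–Robinson fusion of A2 with 4-benzyloxy-2,5-dimethoxybenzoic anhydride A3 would give the 4'-O-benzyl flavone A4, and hydrogenolysis would finish.
Its weakest steps would be:
- The making of A1: this symmetric pentaoxygenated benzene would itself cost several oxidation and protection steps on an air-sensitive arene.
- The Hoesch acylation: the only free CH of A1 lies between two hydroxyls, so O-acylation and oxidation of the ring would compete.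
- The Allan–Robinson ring closure: at about 180 °C the free 5- and 7-hydroxyls would be aroylated and little A4 would be expected.

The four contiguous oxygen-bearing carbons C5–C8 of ring A are taken from squaric acid, and ring A is made last. Rings B and C are first joined as a 2-aryl-3-methoxy-4-pyranone; its lithium derivative adds to dimethyl squarate, and after the two enol ether oxygens have been told apart the 4-pyranyl-cyclobutenone is heated. Ring opening to a dienylketene and 6π electrocyclization onto the pyranone CH form the C4a–C5 bond and, by tautomerization, the hexasubstituted benzene ring with 5-OH, 6-OMe, 7-O and 8-OMe already in place. No pentaoxygenated phenol has to be made or acylated, and no chromone ring has to be closed at high temperature on free phenols.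

Key step: step 8

Remark: the target is achiral; the sp3 carbon of cyclobutenones 12–15 is a racemic stereocentre that the key step destroys. Cyclobutenone numbering below: C1 is the carbonyl carbon, C4 the sp3 carbon.

Step 1
Reactants: 1 2,5-dimethoxyphenol
Product: 2 1,4-dimethoxy-2-(methoxymethoxy)benzene
Conditions: MOMCl (1.3 equiv), i-Pr2NEt (1.5 equiv), CH2Cl2, 0 °C → rt
Reagents that add atoms: chloromethyl methyl ether, COCCl
Why: O-alkylation of the phenol (methoxymethyl ether formation) should give an ether that survives organolithium, zinc and silanolate reagents and falls off with acid in the last step.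

Step 2
Reactants: 2 1,4-dimethoxy-2-(methoxymethoxy)benzene
Product: 3 1-bromo-2,5-dimethoxy-4-(methoxymethoxy)benzene
Conditions: NBS (1.02 equiv), NaHCO3 (0.1 equiv), MeCN, 0 °C → rt, dark
Reagents that add atoms: N-bromosuccinimide, O=C1CCC(=O)N1Br
Why: Electrophilic aromatic bromination should go to the position para to OMOM and ortho to OMe, the site at which 1,2,4-trialkoxybenzenes are halogenated; the other two CH positions are activated by one ortho oxygen only or are flanked by two ether groups.

Step 3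
Reactants: 4 3-hydroxy-4H-pyran-4-one (pyromeconic acid)
Product: 5 2-bromo-3-hydroxy-4H-pyran-4-one
Conditions: NBS (1.0 equiv), DMF, 0 °C → rt
Reagents that add atoms: N-bromosuccinimide, O=C1CCC(=O)N1Br
Why: Electrophilic bromination of the enol should occur at C2, ortho to the hydroxyl, the position at which 3-hydroxy-4-pyranones take up electrophiles (compare C6 of kojic acid and the C2 hydroxyalkylation of pyromeconic acid).

Step 4
Reactants: 5 2-bromo-3-hydroxy-4H-pyran-4-one
Product: 6 2-bromo-3-methoxy-4H-pyran-4-one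
Conditions: MeI (1.5 equiv), K2CO3 (1.2 equiv), acetone, rt
Reagents that add atoms: iodomethane, CI
Why: Williamson O-methylation of the acidic enol sets the future 3-OMe of the flavone; room temperature is chosen to spare the activated C2–Br bond.

Step 5
Reactants: 3 1-bromo-2,5-dimethoxy-4-(methoxymethoxy)benzene; 6 2-bromo-3-methoxy-4H-pyran-4-one
Product: 9 2-[2,5-dimethoxy-4-(methoxymethoxy)phenyl]-3-methoxy-4H-pyran-4-one, via aryllithium 7 (not isolated), via arylzinc chloride 8 (not isolated)
Conditions: 3, n-BuLi (1.05 equiv), THF, −78 °C; ZnCl2 (1.1 equiv), −78 °C → rt; then 6 (0.9 equiv), Pd(PPh3)4 (3 mol %), THF, 50 °C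
Reagents that add atoms: none
Why: Bromine–lithium exchange, transmetalation to zinc and Negishi cross-coupling with the vinylogous acyl bromide 6 (fast oxidative addition) should join rings B and C; the arylzinc does not add to the pyranone carbonyl.

Step 6
Reactants: 9 2-[2,5-dimethoxy-4-(methoxymethoxy)phenyl]-3-methoxy-4H-pyran-4-one; 10 dimethyl squarate (3,4-dimethoxycyclobut-3-ene-1,2-dione)
Product: 13 2,3,4-trimethoxy-4-{6-[2,5-dimethoxy-4-(methoxymethoxy)phenyl]-5-methoxy-4-oxo-4H-pyran-2-yl}cyclobut-2-en-1-one (racemic), via 6-lithiopyranone 11 (not isolated), via lithium alkoxide 12 (not isolated)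
Conditions: LiTMP (1.1 equiv, from 2,2,6,6-tetramethylpiperidine and n-BuLi), THF, −78 °C, 15 min; 10 (1.2 equiv), −78 °C, 30 min; MeOTf (1.2 equiv), −78 → −20 °C; aq. NaHCO3
Reagents that add atoms: methyl trifluoromethanesulfonate, COS(=O)(=O)C(F)(F)F
Why: C–H lithiation next to the ring oxygen (the site at which chromones are metalated by TMP bases), 1,2-addition of the vinyllithium to one carbonyl of the symmetric squarate and O-methylation of the tertiary alkoxide in the same flask are the standard entry to Moore precursors; the new C4 stereocentre is racemic and is destroyed in step 8.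

Step 7
Reactants: 13 2,3,4-trimethoxy-4-{6-[2,5-dimethoxy-4-(methoxymethoxy)phenyl]-5-methoxy-4-oxo-4H-pyran-2-yl}cyclobut-2-en-1-one
Product: 15 2,4-dimethoxy-3-(methoxymethoxy)-4-{6-[2,5-dimethoxy-4-(methoxymethoxy)phenyl]-5-methoxy-4-oxo-4H-pyran-2-yl}cyclobut-2-en-1-one (racemic), via potassium enolate 14 (not isolated)
Conditions: KOSiMe3 (1.05 equiv), THF, 0 °C → rt; then MOMCl (1.3 equiv), 0 °C; Et3N-deactivated silica
Reagents that add atoms: potassium trimethylsilanolate, C[Si](C)(C)[O-].[K+]; chloromethyl methyl ether, COCCl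
Why: Cleavage of a vinylogous ester by addition–elimination at the enone β-carbon (as in the half-hydrolysis of squarate diesters, here with silanolate as a water-free hydroxide equivalent) can touch only the C3 methoxy group; enolate 14 of the 2-methoxycyclobutane-1,3-dione is symmetric about the C2···C4 axis, so O-alkylation at either oxygen gives the same constitution, with OMOM on the carbon that becomes C7 and OMe on the carbon that becomes C6.

Step 8
Reactants: 15 2,4-dimethoxy-3-(methoxymethoxy)-4-{6-[2,5-dimethoxy-4-(methoxymethoxy)phenyl]-5-methoxy-4-oxo-4H-pyran-2-yl}cyclobut-2-en-1-one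
Product: 19 5,7-dihydroxy-2-(4-hydroxy-2,5-dimethoxyphenyl)-3,6,8-trimethoxy-4H-chromen-4-one (the target), via dienylketene 16 (not isolated), via cyclohexadienone 17 (not isolated), via MOM-protected flavone 18 (not isolated)
Conditions: degassed toluene (0.02 M), 110 °C, Ar; evaporate; then 2 M HCl, MeOH/THF, 50 °C
Reagents that add atoms: none
Why: Moore rearrangement: on heating, the cyclobutenone opens by conrotatory 4π electrocyclic cleavage of the C1–C4 bond, the C4 methoxy group turning outward (the known preference of donor substituents), so that the pyranyl group stands cis to the ketene in 16. A thermal 6π electrocyclization then joins the ketene carbon to C3 of the pyranyl group (its enol-ether β-carbon, the only CH next to the point of attachment) and closes ring A as cyclohexadienone 17, whose doubly activated ring-fusion hydrogen shifts to oxygen to give the aromatic ring of 18. In this one operation the C4a–C5 bond and the whole hexasubstituted ring A are formed, with 5-OH from the ketene oxygen, 6-OMe and 7-OMOM from C2 and C3 of the cyclobutenone and 8-OMe from the C4 ether, so no regiochemical choice is left; closure on the ring oxygen would give only a reversible zwitterion. The closest known reaction type is the thermal ring expansion of 4-aryl-, 4-heteroaryl- and 4-alkenyl-4-alkoxy-2,3-dialkoxycyclobutenones to monoprotected hydroquinones. The racemic stereocentre of 15 is destroyed and no new one is formed. Methanolic HCl then removes both methoxymethyl groups, while the chelated 5-OH, the 3-methoxy enol ether and the aryl methyl ethers should be stable to it.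

Compound list
1 | 2,5-dimethoxyphenol | COc1ccc(OC)c(O)c1 | starting material
2 | 1,4-dimethoxy-2-(methoxymethoxy)benzene | COCOc1cc(OC)ccc1OC | intermediate
3 | 1-bromo-2,5-dimethoxy-4-(methoxymethoxy)benzene | COCOc1cc(OC)c(Br)cc1OC | intermediate
4 | 3-hydroxy-4H-pyran-4-one (pyromeconic acid) | O=c1ccocc1O | starting material
5 | 2-bromo-3-hydroxy-4H-pyran-4-one | O=c1ccoc(Br)c1O | intermediate
6 | 2-bromo-3-methoxy-4H-pyran-4-one | COc1c(Br)occc1=O | intermediate
7 | [2,5-dimethoxy-4-(methoxymethoxy)phenyl]lithium | [Li]c1cc(OC)c(OCOC)cc1OC | intermediate (not isolated)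
8 | [2,5-dimethoxy-4-(methoxymethoxy)phenyl]zinc chloride | Cl[Zn]c1cc(OC)c(OCOC)cc1OC | intermediate (not isolated)
9 | 2-[2,5-dimethoxy-4-(methoxymethoxy)phenyl]-3-methoxy-4H-pyran-4-one | COCOc1cc(OC)c(-c2occc(=O)c2OC)cc1OC | intermediate
10 | dimethyl squarate (3,4-dimethoxycyclobut-3-ene-1,2-dione) | COC1=C(OC)C(=O)C1=O | starting material
11 | {6-[2,5-dimethoxy-4-(methoxymethoxy)phenyl]-5-methoxy-4-oxo-4H-pyran-2-yl}lithium | [Li]c1cc(=O)c(OC)c(-c2cc(OC)c(OCOC)cc2OC)o1 | intermediate (not isolated)
12 | lithium 2,3-dimethoxy-4-oxo-1-{6-[2,5-dimethoxy-4-(methoxymethoxy)phenyl]-5-methoxy-4-oxo-4H-pyran-2-yl}cyclobut-2-en-1-olate (racemic) | [Li+].[O-]C1(c2cc(=O)c(OC)c(-c3cc(OC)c(OCOC)cc3OC)o2)C(OC)=C(OC)C1=O | intermediate (not isolated)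
13 | 2,3,4-trimethoxy-4-{6-[2,5-dimethoxy-4-(methoxymethoxy)phenyl]-5-methoxy-4-oxo-4H-pyran-2-yl}cyclobut-2-en-1-one (racemic) | COC1=C(OC)C(OC)(c2cc(=O)c(OC)c(-c3cc(OC)c(OCOC)cc3OC)o2)C1=O | intermediate
14 | potassium 2,4-dimethoxy-3-oxo-4-{6-[2,5-dimethoxy-4-(methoxymethoxy)phenyl]-5-methoxy-4-oxo-4H-pyran-2-yl}cyclobut-1-en-1-olate (racemic) | [K+].[O-]C1=C(OC)C(=O)C1(OC)c1cc(=O)c(OC)c(-c2cc(OC)c(OCOC)cc2OC)o1 | intermediate (not isolated)
15 | 2,4-dimethoxy-3-(methoxymethoxy)-4-{6-[2,5-dimethoxy-4-(methoxymethoxy)phenyl]-5-methoxy-4-oxo-4H-pyran-2-yl}cyclobut-2-en-1-one (racemic) | COCOC1=C(OC)C(=O)C1(OC)c1cc(=O)c(OC)c(-c2cc(OC)c(OCOC)cc2OC)o1 | intermediate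
16 | (3Z)-2,4-dimethoxy-3-(methoxymethoxy)-4-{6-[2,5-dimethoxy-4-(methoxymethoxy)phenyl]-5-methoxy-4-oxo-4H-pyran-2-yl}buta-1,3-dien-1-one | O=C=C(OC)/C(OCOC)=C(/OC)c1cc(=O)c(OC)c(-c2cc(OC)c(OCOC)cc2OC)o1 | intermediate (not isolated)
17 | 2-[2,5-dimethoxy-4-(methoxymethoxy)phenyl]-3,6,8-trimethoxy-7-(methoxymethoxy)-4aH-chromene-4,5-dione (racemic) | COCOC1=C(OC)C(=O)C2C(=O)C(OC)=C(c3cc(OC)c(OCOC)cc3OC)OC2=C1OC | intermediate (not isolated)
18 | 5-hydroxy-2-[2,5-dimethoxy-4-(methoxymethoxy)phenyl]-3,6,8-trimethoxy-7-(methoxymethoxy)-4H-chromen-4-one | COCOc1cc(OC)c(-c2oc3c(OC)c(OCOC)c(OC)c(O)c3c(=O)c2OC)cc1OC | intermediate (not isolated)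
19 | 5,7-dihydroxy-2-(4-hydroxy-2,5-dimethoxyphenyl)-3,6,8-trimethoxy-4H-chromen-4-one (5,7,4'-trihydroxy-3,6,8,2',5'-pentamethoxyflavone, achiral) | COc1cc(-c2oc3c(OC)c(O)c(OC)c(O)c3c(=O)c2OC)c(OC)cc1O | target

Total step count: 8. Longest linear sequence: 6 steps (steps 1, 2, 5, 6, 7, 8 or steps 3, 4, 5, 6, 7, 8).

Steps most likely to fail

Step 6. The lithiated pyranone may open its ring or add to unreacted 9 before it meets the squarate, deprotonation may also take place next to the carbonyl, and methyl triflate may alkylate the pyranone carbonyl oxygen. The fallback sets out from 9 and comes back at 13. C–H zincation with TMPZnCl·LiCl (TMP = 2,2,6,6-tetramethylpiperidide) at 25 °C, the base known to zincate chromones next to the ring oxygen, would give the zinc reagent {6-[2,5-dimethoxy-4-(methoxymethoxy)phenyl]-5-methoxy-4-oxo-4H-pyran-2-yl}zinc chloride F1, and iodine would turn it into the 6-iodopyranone F2. Iodine–magnesium exchange with i-PrMgCl·LiCl at −40 °C would give the Grignard reagent F3, which would add to 10; aqueous work-up would give the carbinol F4, and MeI/Ag2O would methylate it to 13.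

Step 7. The silanolate may attack the pyranone ring or the cyclobutenone carbonyl (ring cleavage) instead of C3, and the enolate may be alkylated on carbon. The fallback sets out from 10 and 9 and comes back at 19; it tells the two oxygens apart in the squarate instead. Mono-transesterification of 10 with benzyl alcohol would give benzyl methyl squarate F5. Lithiated 9 (11) would add to it without selectivity, and after quenching with MeOTf chromatography would separate the wanted adduct F6 (benzyloxy on C3) from its isomer F7 (benzyloxy on C2). Heating F6 as in step 8 would give the 7-O-benzyl flavone F8. Hydrogenolysis (H2, Pd/C) would give the 4'-O-methoxymethyl flavone F9, and methanolic HCl would give 19.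

Step 8. The vinylogous methoxymethyl ester may be lost under heat (traces of acid or water) before the ring opens, after which the free 1,3-dione would break up into two ketenes; slow closure of the ketene onto the electron-poor pyranone would leave time for this. The fallback sets out from 14 and comes back at 19; it carries O7 through the rearrangement as a silyl enol ether with no acetal linkage. Trapping 14 on oxygen with i-Pr3SiOTf would give the triisopropylsilyl enol ether F10. Thermolysis would give the 7-O-triisopropylsilyl flavone F11, Bu4NF would give F9, and methanolic HCl would give 19.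

Further compounds
F1 | step 6 | {6-[2,5-dimethoxy-4-(methoxymethoxy)phenyl]-5-methoxy-4-oxo-4H-pyran-2-yl}zinc chloride | COCOc1cc(OC)c(-c2oc([Zn]Cl)cc(=O)c2OC)cc1OC
F2 | step 6 | 2-[2,5-dimethoxy-4-(methoxymethoxy)phenyl]-6-iodo-3-methoxy-4H-pyran-4-one | COCOc1cc(OC)c(-c2oc(I)cc(=O)c2OC)cc1OC
F3 | step 6 | {6-[2,5-dimethoxy-4-(methoxymethoxy)phenyl]-5-methoxy-4-oxo-4H-pyran-2-yl}magnesium chloride | COCOc1cc(OC)c(-c2oc([Mg]Cl)cc(=O)c2OC)cc1OC
F4 | step 6 | 4-hydroxy-2,3-dimethoxy-4-{6-[2,5-dimethoxy-4-(methoxymethoxy)phenyl]-5-methoxy-4-oxo-4H-pyran-2-yl}cyclobut-2-en-1-one (racemic) | COC1=C(OC)C(O)(c2cc(=O)c(OC)c(-c3cc(OC)c(OCOC)cc3OC)o2)C1=O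
F5 | step 7 | 3-(benzyloxy)-4-methoxycyclobut-3-ene-1,2-dione | COC1=C(OCc2ccccc2)C(=O)C1=O
F6 | step 7 | 3-(benzyloxy)-2,4-dimethoxy-4-{6-[2,5-dimethoxy-4-(methoxymethoxy)phenyl]-5-methoxy-4-oxo-4H-pyran-2-yl}cyclobut-2-en-1-one (racemic) | COC1=C(OCc2ccccc2)C(OC)(c2cc(=O)c(OC)c(-c3cc(OC)c(OCOC)cc3OC)o2)C1=O
F7 | step 7 | 2-(benzyloxy)-3,4-dimethoxy-4-{6-[2,5-dimethoxy-4-(methoxymethoxy)phenyl]-5-methoxy-4-oxo-4H-pyran-2-yl}cyclobut-2-en-1-one (racemic) | COC1=C(OCc2ccccc2)C(=O)C1(OC)c1cc(=O)c(OC)c(-c2cc(OC)c(OCOC)cc2OC)o1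
F8 | step 7 | 7-(benzyloxy)-5-hydroxy-2-[2,5-dimethoxy-4-(methoxymethoxy)phenyl]-3,6,8-trimethoxy-4H-chromen-4-one | COCOc1cc(OC)c(-c2oc3c(OC)c(OCc4ccccc4)c(OC)c(O)c3c(=O)c2OC)cc1OC
F9 | step 7 | 5,7-dihydroxy-2-[2,5-dimethoxy-4-(methoxymethoxy)phenyl]-3,6,8-trimethoxy-4H-chromen-4-one | COCOc1cc(OC)c(-c2oc3c(OC)c(O)c(OC)c(O)c3c(=O)c2OC)cc1OC
F10 | step 8 | 2,4-dimethoxy-3-[(triisopropylsilyl)oxy]-4-{6-[2,5-dimethoxy-4-(methoxymethoxy)phenyl]-5-methoxy-4-oxo-4H-pyran-2-yl}cyclobut-2-en-1-one (racemic) | CC(C)[Si](OC1=C(OC)C(=O)C1(OC)c1cc(=O)c(OC)c(-c2cc(OC)c(OCOC)cc2OC)o1)(C(C)C)C(C)C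
F11 | step 8 | 5-hydroxy-2-[2,5-dimethoxy-4-(methoxymethoxy)phenyl]-3,6,8-trimethoxy-7-[(triisopropylsilyl)oxy]-4H-chromen-4-one | COCOc1cc(OC)c(-c2oc3c(OC)c(O[Si](C(C)C)(C(C)C)C(C)C)c(OC)c(O)c3c(=O)c2OC)cc1OC
A1 | direct plan | 2,4-dimethoxybenzene-1,3,5-triol | COc1c(O)cc(O)c(OC)c1O
A2 | direct plan | 2-methoxy-1-(2,4,6-trihydroxy-3,5-dimethoxyphenyl)ethan-1-one | COCC(=O)c1c(O)c(OC)c(O)c(OC)c1O
A3 | direct plan | 4-(benzyloxy)-2,5-dimethoxybenzoic anhydride | COc1cc(OCc2ccccc2)c(OC)cc1C(=O)OC(=O)c1cc(OC)c(OCc2ccccc2)cc1OC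
A4 | direct plan | 2-[4-(benzyloxy)-2,5-dimethoxyphenyl]-5,7-dihydroxy-3,6,8-trimethoxy-4H-chromen-4-one | COc1cc(-c2oc3c(OC)c(O)c(OC)c(O)c3c(=O)c2OC)c(OC)cc1OCc1ccccc1
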